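At 2.50 h, the last reading of the zeta run, target stands at 12%, just as at 2.00 h, while dissolved substrate is still rising; we ask what that means for a flask read at 8.0 h.

| flask | solid substrate | partner | remark | time |
|---|---|---|---|---|
| zeta | 0.10 M | 1.1 equiv | run made earlier |  |
| flask | 0.050 M | 1.10 equiv |  | 8.0 h |

zeta run (percent of the solid substrate charged)

| time / h | target / % | dissolved substrate / % |
|---|---|---|
| 0.500 | 2 | 6 |
| 1.00 | 4 | 11 |
| 1.33 | 5 | 15 |
| 2.00 | 12 | 19 |
| 2.50 | 12 | 24 |

(each reading ± 1.5 percentage points)

- solid substrate is a solid; its amount is given per volume of the solution
- what was read earlier has a scatter of 1.5 percentage points, one standard deviation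
- on the list of suspects stand: solid substrate <-> dissolved substrate; dissolved substrate + partner -> target; partner -> side product; partner -> decomposed reagent
- at the start none of the solid substrate is in solution
- dissolved substrate means what is dissolved; the solid is not counted in it

1. amount of target at 8.0 h, in percent of the solid substrate charged
2. concentration of dissolved substrate in solution at 8.0 h, in percent of saturation

There are two ways to the target gained between those last readings of the zeta run. The first takes a coupling coefficient κ, target divided by the time-integral of dissolved substrate. With a straight dissolved curve up to 1.33 h, κ reads 0.501 h⁻¹, and held steady it promises 5.4 percentage points. The second way is the readings themselves, which show no gain, with a scatter of 1.5 points each.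

We doubt κ, since holding it steady assumes the partner keeps its strength. The partner's balance tests that: the zeta run charged 0.110 M and coupling used 0.0120 M. This gives φ, the share of charged partner that ends as target, 10.9%. Coupling took too little to stall itself, so we suspect the partner leaves by the routes to side product and decomposed reagent.

We assume those losses are first order and that dissolving ignores the amount of solid. Then at half the charge the flask has the same dissolved curve in molar terms, and φ carries over. Our reckoning for the flask is 12.0% target. Dissolving ran at 0.0144 M h⁻¹ in the zeta run, which would take the flask's charge in 3.47 h, less than 8.0 h. But dissolved substrate in the zeta run was still rising at its last reading of 24%, so that run gives us no saturation level, and we put no figure on the second question.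

The forecast differs, at 48% and 20%, reasoning that “Partner is half as concentrated, so coupling is slower”.

The flask gives 14.4% target and 98.7% of saturation. At 8.00 h it holds 0.00639% of its partner, the limiting reagent here despite 1.10 equiv charged.

    solid substrate ⇌ dissolved substrate, rate k1*(cs1 - [dissolved substrate]) while solid is left; crystals form when [dissolved substrate] > cs1 (solubility = 35.0 mM, k = 0.610 h⁻¹)
    dissolved substrate + partner → target (k = 12.0 M⁻¹ h⁻¹)
    partner → side product (k = 0.530 h⁻¹)
    partner → decomposed reagent (k = 0.360 h⁻¹)

The flask's share of partner ending as target is 13.1%, beside the 10.9% read earlier. For the neighbour charged with 0.280 equiv, φ gives 3.05% target, and that neighbour gave 3.92%.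

(Readings and results were computed for an exercise, noise included.)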